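The depside is cut inside ring B, not at the ester between the rings. Ring B is a pentasubstituted benzene in which C1 (carboxyl) and C6 (pentyl) map onto the triple bond of an oct-2-ynoate, and C2(OH)–C3(Cl)–C4(OMe)–C5(H) map onto a 2-chloro-1,3-dimethoxy-1-silyloxybutadiene. One Diels–Alder/aromatisation forms C1–C2 and C5–C6, closes ring B and fixes the chlorine position, so ring A is only ever acylated by an unhindered ynoic acid. The precursor is the ring A phenol (acid as tert-butyl ester, ortho-hydroxyl as MOM ether) carrying the oct-2-ynoyl group on its C4 oxygen; acid then releases the target.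

Key step: step 8

Remark: ring B is numbered from the carbon bearing the ester carbonyl and ring A from the carbon bearing the carboxyl group; the target has no stereocentre, and the E/Z mixtures of the enol ether and of the diene converge on one product.

Step 1
Reactants: 1 2-hydroxy-6-methylbenzoic acid
Product: 2 tert-butyl 2-hydroxy-6-methylbenzoate
Conditions: Me2NCH(OtBu)2 (4 equiv), PhMe, 80 °C
Reagents that add atoms: N,N-dimethylformamide di-tert-butyl acetal, CN(C)C(OC(C)(C)C)OC(C)(C)C
Why: Amide-acetal esterification (carboxylic acid O-alkylation): the carboxylate is tert-butylated at oxygen by the protonated acetal, so the crowded 2,6-disubstituted acyl carbon is never attacked, and the weaker, hydrogen-bonded phenol should stay free.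

Step 2
Reactants: 2 tert-butyl 2-hydroxy-6-methylbenzoate
Product: 3 tert-butyl 2-(methoxymethoxy)-6-methylbenzoate
Conditions: NaH, MOMCl, DMF, 0 °C to rt
Reagents that add atoms: chloromethyl methyl ether, COCCl
Why: Williamson ether synthesis: NaH converts the chelated phenol into its phenoxide, which is alkylated by the highly reactive alpha-chloro ether, while the tert-butyl ester is inert to the base and to the alkylating agent.

Step 3
Reactants: 3 tert-butyl 2-(methoxymethoxy)-6-methylbenzoate; 4 1-bromobutane
Product: 6 tert-butyl 2-(methoxymethoxy)-6-pentylbenzoate, via lateral benzyllithium 5 (not isolated)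
Conditions: LiN(iPr)2, THF, −78 °C; then 4, DMPU, −78 °C to 0 °C
Reagents that add atoms: none
Why: Lateral lithiation and alkylation of an ortho-toluate: LiN(iPr)2 removes a proton from the C6 methyl group because the benzylic anion is conjugated with the ester, and SN2 reaction with the primary bromide turns methyl into pentyl, the bulky doubly ortho-flanked tert-butyl ester suppressing self-condensation and the amide base being too weak to metalate the ring next to the MOM ether.

Step 4
Reactants: 6 tert-butyl 2-(methoxymethoxy)-6-pentylbenzoate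
Product: 8 tert-butyl 4-hydroxy-2-(methoxymethoxy)-6-pentylbenzoate, via aryl pinacol boronate 7 (not isolated)
Conditions: [Ir(OMe)(cod)]2 (cat., cod = cycloocta-1,5-diene), 4,4'-di-tert-butyl-2,2'-bipyridine (cat.), B2pin2 (1 equiv), THF, 80 °C; then 30% aq H2O2, aq NaOH, 0 °C
Reagents that add atoms: bis(pinacolato)diboron, CC1(C)OB(OC1(C)C)B1OC(C)(C)C(C)(C)O1 (boryl group of 7); hydrogen peroxide, OO (phenol oxygen of 8)
Why: Sterically governed iridium-catalysed aromatic C–H borylation followed by oxidation of the C–B bond: of the three ring hydrogens only the one at C4 has no ortho substituent, so the boryl group and then the hydroxyl should enter there, and alkaline peroxide leaves the MOM ether and the hindered tert-butyl ester untouched.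

Step 5
Reactants: 8 tert-butyl 4-hydroxy-2-(methoxymethoxy)-6-pentylbenzoate; 9 oct-2-ynoic acid
Product: 10 tert-butyl 2-(methoxymethoxy)-4-(oct-2-ynoyloxy)-6-pentylbenzoate
Conditions: DCC, DMAP (cat.), CH2Cl2, 0 °C to rt
Reagents that add atoms: none
Why: Steglich esterification: the carbodiimide activates the unhindered ynoic acid and the C4 phenol, the only free nucleophile in 8, is acylated at low temperature, where addition of DMAP to the triple bond should not compete.

Step 6
Reactants: 11 methyl 2-chloro-3-oxobutanoate (methyl 2-chloroacetoacetate, racemic)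
Product: 13 methyl 2-chloro-3-methoxybut-2-enoate (E/Z mixture), via dimethyl ketal 12 (not isolated)
Conditions: HC(OMe)3, MeOH, H2SO4 (cat.), rt; then TsOH (cat.), heat, distil
Reagents that add atoms: trimethyl orthoformate, COC(OC)OC
Why: Orthoester-mediated ketalisation of the ketone and acid-catalysed loss of methanol on distillation (enol ether formation from a beta-keto ester) should give the conjugated beta-methoxy enoate, and any deconjugated but-3-enoate isomer would be deprotonated to the same dienolate in step 7.

Step 7
Reactants: 13 methyl 2-chloro-3-methoxybut-2-enoate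
Product: 15 2-chloro-1,3-dimethoxy-1-(trimethylsilyloxy)buta-1,3-diene (E/Z mixture), via lithium dienolate 14 (not isolated)
Conditions: LiN(iPr)2, THF, −78 °C; then Me3SiCl, −78 °C to rt; filtration under argon, short-path distillation
Reagents that add atoms: chlorotrimethylsilane, C[Si](C)(C)Cl
Why: Vinylogous (gamma) deprotonation of a beta-alkoxy enoate and O-silylation of the lithium dienolate, the standard entry to 1,1,3-trioxygenated silyl ketene-acetal dienes; the vinylic chloride should not be exchanged or eliminated by the amide base at −78 °C, and the hard silyl chloride should react at oxygen.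

Step 8
Reactants: 10 tert-butyl 2-(methoxymethoxy)-4-(oct-2-ynoyloxy)-6-pentylbenzoate; 15 2-chloro-1,3-dimethoxy-1-(trimethylsilyloxy)buta-1,3-diene (3 equiv)
Product: 17 tert-butyl 4-[(3-chloro-2-hydroxy-4-methoxy-6-pentylbenzoyl)oxy]-2-(methoxymethoxy)-6-pentylbenzoate, via cyclohexa-1,4-diene cycloadduct 16 (not isolated)
Conditions: PhMe, 100 °C, sealed tube; then 0.5 M aq citric acid, THF, rt
Reagents that add atoms: none
Why: Normal-electron-demand Diels–Alder reaction between the electron-rich ketene-acetal diene 15 and the electron-poor triple bond of 10, asynchronous or in the limit a Michael addition followed by Claisen-type closure: the CH2 terminus of 15 bonds to the pentyl-bearing beta carbon (C5–C6 of ring B) and the ketene-acetal carbon to the alpha carbon (C1–C2), giving cycloadduct 16. On acidic work-up the silyl group is removed, the mixed ketal at C2 collapses to the ketone with loss of methanol, and the cyclohexa-2,5-dienone tautomerises to the C2 phenol, so that OH, Cl, OMe and H end at C2, C3, C4 and C5 as delivered by the diene. The closest known reaction type is the Diels–Alder/aromatisation of 1,1,3-trioxygenated silyl ketene-acetal dienes with acetylenic esters, which turns beta-alkyl ynoates into 6-alkyl resorcylates; the chlorine on the diene is expected to slow the addition, hence heating and excess diene. Ring B is closed intermolecularly as a six-membered carbocycle in a [4+2] mode by two C–C bonds (in the stepwise limit the second bond forms by 6-exo-trig attack on the silylated ester carbon). No stereocentre remains, since the ketal carbon of 16 is the only one formed and is erased on aromatisation, which is why the E/Z composition of 15 does not matter. The step needs regioselectivity and chemoselectivity: the first follows from the matched polarisation (largest HOMO coefficient at the diene CH2, largest LUMO coefficient at the ynoate beta carbon), the second from the absence of acidic protons in 10 and from the hindered, unreactive tert-butyl benzoate.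

Step 9
Reactants: 17 tert-butyl 4-[(3-chloro-2-hydroxy-4-methoxy-6-pentylbenzoyl)oxy]-2-(methoxymethoxy)-6-pentylbenzoate
Product: 18 4-[(3-chloro-2-hydroxy-4-methoxy-6-pentylbenzoyl)oxy]-2-hydroxy-6-pentylbenzoic acid
Conditions: TFA/CH2Cl2/H2O (10:10:1), 0 °C to rt
Reagents that add atoms: none
Why: Acidolysis: TFA cleaves the tert-butyl ester through the tert-butyl cation (lost as 2-methylpropene) and hydrolyses the MOM acetal with the added water, whereas the aryl ester between the rings, the methyl ether, the aryl chloride and the free salicylic acid should be stable to non-nucleophilic acid at room temperature.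

Compound list
1 | 2-hydroxy-6-methylbenzoic acid | Cc1cccc(O)c1C(=O)O | starting material
2 | tert-butyl 2-hydroxy-6-methylbenzoate | Cc1cccc(O)c1C(=O)OC(C)(C)C | intermediate
3 | tert-butyl 2-(methoxymethoxy)-6-methylbenzoate | Cc1cccc(OCOC)c1C(=O)OC(C)(C)C | intermediate
4 | 1-bromobutane | CCCCBr | starting material
5 | tert-butyl 2-(lithiomethyl)-6-(methoxymethoxy)benzoate | [Li]Cc1cccc(OCOC)c1C(=O)OC(C)(C)C | intermediate (not isolated)
6 | tert-butyl 2-(methoxymethoxy)-6-pentylbenzoate | CCCCCc1cccc(OCOC)c1C(=O)OC(C)(C)C | intermediate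
7 | tert-butyl 2-(methoxymethoxy)-6-pentyl-4-(4,4,5,5-tetramethyl-1,3,2-dioxaborolan-2-yl)benzoate | CCCCCc1cc(B2OC(C)(C)C(C)(C)O2)cc(OCOC)c1C(=O)OC(C)(C)C | intermediate (not isolated)
8 | tert-butyl 4-hydroxy-2-(methoxymethoxy)-6-pentylbenzoate | CCCCCc1cc(O)cc(OCOC)c1C(=O)OC(C)(C)C | intermediate
9 | oct-2-ynoic acid | CCCCCC#CC(=O)O | starting material
10 | tert-butyl 2-(methoxymethoxy)-4-(oct-2-ynoyloxy)-6-pentylbenzoate | CCCCCC#CC(=O)Oc1cc(CCCCC)c(C(=O)OC(C)(C)C)c(OCOC)c1 | intermediate
11 | methyl 2-chloro-3-oxobutanoate (methyl 2-chloroacetoacetate, racemic) | CC(=O)C(Cl)C(=O)OC | starting material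
12 | methyl 2-chloro-3,3-dimethoxybutanoate (racemic) | COC(C)(OC)C(Cl)C(=O)OC | intermediate (not isolated)
13 | methyl 2-chloro-3-methoxybut-2-enoate (E/Z mixture) | COC(C)=C(Cl)C(=O)OC | intermediate
14 | lithium 2-chloro-1,3-dimethoxybuta-1,3-dien-1-olate | C=C(OC)C(Cl)=C(OC)O[Li] | intermediate (not isolated)
15 | 2-chloro-1,3-dimethoxy-1-(trimethylsilyloxy)buta-1,3-diene (E/Z mixture) | C=C(OC)C(Cl)=C(OC)O[Si](C)(C)C | intermediate
16 | tert-butyl 4-{[5-chloro-4,6-dimethoxy-2-pentyl-6-(trimethylsilyloxy)cyclohexa-1,4-diene-1-carbonyl]oxy}-2-(methoxymethoxy)-6-pentylbenzoate (racemic at the ketal carbon) | CCCCCC1=C(C(=O)Oc2cc(CCCCC)c(C(=O)OC(C)(C)C)c(OCOC)c2)C(OC)(O[Si](C)(C)C)C(Cl)=C(OC)C1 | intermediate (not isolated)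
17 | tert-butyl 4-[(3-chloro-2-hydroxy-4-methoxy-6-pentylbenzoyl)oxy]-2-(methoxymethoxy)-6-pentylbenzoate | CCCCCc1cc(OC(=O)c2c(CCCCC)cc(OC)c(Cl)c2O)cc(OCOC)c1C(=O)OC(C)(C)C | intermediate
18 | 4-[(3-chloro-2-hydroxy-4-methoxy-6-pentylbenzoyl)oxy]-2-hydroxy-6-pentylbenzoic acid | CCCCCc1cc(OC(=O)c2c(CCCCC)cc(OC)c(Cl)c2O)cc(O)c1C(=O)O | target

Total step count: 9 (steps 1–5 build the ring A ynoate, steps 6–7 the diene, step 8 is the key step, step 9 the deprotection).
Longest linear sequence: 7 steps (steps 1, 2, 3, 4, 5, 8, 9).

Steps most likely to fail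

Step 8. The cycloaddition may be slower than thermal decomposition or adventitious protonation of the diene, because the chlorine lowers the nucleophilicity of the diene and the beta carbon of the ynoate carries an alkyl chain. On aromatisation silanol may also be lost instead of methanol, which would leave a methyl ether at C2. The fallback sets out from phenol 8 and a purchased arene and comes back to the route at 17; ring B is built by classical arene chemistry and attached by esterification. Purchased 1,3-dimethoxy-5-pentylbenzene F1 is lithiated between its two methoxy groups (n-BuLi, THF, 0 °C) to (2,6-dimethoxy-4-pentylphenyl)lithium F2, which is chlorinated with C2Cl6 to 2-chloro-1,3-dimethoxy-5-pentylbenzene F3. Rieche formylation (Cl2CHOMe, TiCl4, CH2Cl2) at one of the two equivalent free positions should give 3-chloro-2,4-dimethoxy-6-pentylbenzaldehyde F4. BCl3 (CH2Cl2, −78 °C to 0 °C) should remove only the methyl group ortho to the aldehyde, giving 3-chloro-2-hydroxy-4-methoxy-6-pentylbenzaldehyde F5. Pinnick oxidation (NaClO2, NaH2PO4, 2-methylbut-2-ene, t-BuOH/H2O) gives 3-chloro-2-hydroxy-4-methoxy-6-pentylbenzoic acid F6. Carbodiimide coupling of F6 with 8 (DCC, cat. DMAP, PhMe) would then give 17, at the price of acylating with a hindered acid.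

Step 7. Silylation at carbon instead of oxygen, incomplete gamma-deprotonation of the chlorinated enoate, or hydrolysis of the moisture-sensitive diene during isolation may leave too little usable diene. The fallback sets out from 11 and 10 and comes back at 17; the C4 oxygen is carried as a silyl ether and methylated after ring formation. Ketoester 11 is O-silylated (Me3SiCl, Et3N) to methyl 2-chloro-3-(trimethylsilyloxy)but-2-enoate F7. LiN(iPr)2 and then Me3SiCl convert F7, through lithium 2-chloro-1-methoxy-3-(trimethylsilyloxy)buta-1,3-dien-1-olate F8, into 2-chloro-1-methoxy-1,3-bis(trimethylsilyloxy)buta-1,3-diene F9. Heating F9 with 10 in toluene gives the cycloadduct tert-butyl 4-{[5-chloro-6-methoxy-2-pentyl-4,6-bis(trimethylsilyloxy)cyclohexa-1,4-diene-1-carbonyl]oxy}-2-(methoxymethoxy)-6-pentylbenzoate F10. Mild acid work-up aromatises it to tert-butyl 4-[(3-chloro-2,4-dihydroxy-6-pentylbenzoyl)oxy]-2-(methoxymethoxy)-6-pentylbenzoate F11. Selective methylation of the C4 hydroxyl of ring B, which is not hydrogen-bonded (MeI 1 equiv, K2CO3, acetone, rt), would give 17.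

Step 9. The cations released (tert-butyl, methoxymethyl and the formaldehyde derived from it) may be captured by the electron-rich rings, and the liberated salicylic acid may decarboxylate on prolonged contact with strong acid. The fallback sets out from 17 and comes back at 18; the two groups are removed in two stages with a thiol trap. ZnBr2 and n-PrSH (CH2Cl2, 0 °C) remove the MOM group, the thiol capturing the methoxymethyl unit, to give tert-butyl 4-[(3-chloro-2-hydroxy-4-methoxy-6-pentylbenzoyl)oxy]-2-hydroxy-6-pentylbenzoate F12. Brief treatment of F12 with TFA/CH2Cl2 at 0 °C then cleaves only the tert-butyl ester and gives 18.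

Further compounds
F1 | step 8 | 1,3-dimethoxy-5-pentylbenzene (purchased) | CCCCCc1cc(OC)cc(OC)c1
F2 | step 8 | (2,6-dimethoxy-4-pentylphenyl)lithium | [Li]c1c(OC)cc(CCCCC)cc1OC
F3 | step 8 | 2-chloro-1,3-dimethoxy-5-pentylbenzene | CCCCCc1cc(OC)c(Cl)c(OC)c1
F4 | step 8 | 3-chloro-2,4-dimethoxy-6-pentylbenzaldehyde | CCCCCc1cc(OC)c(Cl)c(OC)c1C=O
F5 | step 8 | 3-chloro-2-hydroxy-4-methoxy-6-pentylbenzaldehyde | CCCCCc1cc(OC)c(Cl)c(O)c1C=O
F6 | step 8 | 3-chloro-2-hydroxy-4-methoxy-6-pentylbenzoic acid | CCCCCc1cc(OC)c(Cl)c(O)c1C(=O)O
F7 | step 7 | methyl 2-chloro-3-(trimethylsilyloxy)but-2-enoate (E/Z mixture) | CC(O[Si](C)(C)C)=C(Cl)C(=O)OC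
F8 | step 7 | lithium 2-chloro-1-methoxy-3-(trimethylsilyloxy)buta-1,3-dien-1-olate | C=C(O[Si](C)(C)C)C(Cl)=C(OC)O[Li]
F9 | step 7 | 2-chloro-1-methoxy-1,3-bis(trimethylsilyloxy)buta-1,3-diene | C=C(O[Si](C)(C)C)C(Cl)=C(OC)O[Si](C)(C)C
F10 | step 7 | tert-butyl 4-{[5-chloro-6-methoxy-2-pentyl-4,6-bis(trimethylsilyloxy)cyclohexa-1,4-diene-1-carbonyl]oxy}-2-(methoxymethoxy)-6-pentylbenzoate | CCCCCC1=C(C(=O)Oc2cc(CCCCC)c(C(=O)OC(C)(C)C)c(OCOC)c2)C(OC)(O[Si](C)(C)C)C(Cl)=C(O[Si](C)(C)C)C1
F11 | step 7 | tert-butyl 4-[(3-chloro-2,4-dihydroxy-6-pentylbenzoyl)oxy]-2-(methoxymethoxy)-6-pentylbenzoate | CCCCCc1cc(OC(=O)c2c(CCCCC)cc(O)c(Cl)c2O)cc(OCOC)c1C(=O)OC(C)(C)C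
F12 | step 9 | tert-butyl 4-[(3-chloro-2-hydroxy-4-methoxy-6-pentylbenzoyl)oxy]-2-hydroxy-6-pentylbenzoate | CCCCCc1cc(OC(=O)c2c(CCCCC)cc(OC)c(Cl)c2O)cc(O)c1C(=O)OC(C)(C)C
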